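**Strategy.** The route rests on disconnecting the bond between the gem-dimethyl quaternary carbon C4 and the ring-fusion methine C3a of the seven-membered ring of the decahydroazulene. The key step exploits that the exocyclic methylene carbon C8 sits on the other ring-fusion carbon C8a: at ketone level, C8=O makes C3a the β-carbon of a 1-acylcyclopentene. Hydrogen-atom transfer to a pendant isopropenyl group gives a tertiary radical that closes the seven-membered ring 7-endo, creating the quaternary carbon, the ring and both ring-fusion stereocentres in one operation. The precursor is a monocyclic cyclopentenyl 4-methylpent-4-enyl ketone that already carries the quaternary methyl carbon and the complete diacetoxy lactone side chain.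

Key step: step 13

Remark: locants follow the decahydroazulene numbering of the target (C1 quaternary methyl carbon, C3a and C8a ring fusion, C4 gem-dimethyl carbon, C8 methylidene carbon); the facial rule of the chiral-imine Michael addition known for 2-methylcyclohexanone is assumed to hold for 2-methylcyclopentanone.

Step 1
Reactants: 1 (tert-butyldimethylsilyloxy)acetaldehyde; 2 nitromethane
Product: 5 (E)-tert-butyldimethyl[(3-nitroprop-2-en-1-yl)oxy]silane, via nitroaldol 3 (not isolated), via mesylate 4 (not isolated)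
Conditions: MeNO2 (5 equiv), Et3N (0.1 equiv), 0 °C to rt; evaporate; MsCl, Et3N, CH2Cl2, −30 °C
Reagents that add atoms: none
Why: Henry (nitroaldol) addition followed by mesylation and base-induced elimination should give the conjugated nitroalkene as the thermodynamically favoured E isomer; no stereocentre is formed.

Step 2
Reactants: 6 2-methylcyclopentan-1-one; 7 (R)-1-phenylethylamine; 5 (E)-tert-butyldimethyl[(3-nitroprop-2-en-1-yl)oxy]silane
Product: 10 (S)-2-[(S)-1-(tert-butyldimethylsilyloxy)-3-nitropropan-2-yl]-2-methylcyclopentan-1-one, via imine 8 (not isolated), via adduct imine 9 (not isolated)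
Conditions: toluene, reflux, Dean–Stark; then 5, THF, −20 °C to rt; then 10 % aq. AcOH, rt
Reagents that add atoms: water O
Why: Asymmetric Michael addition of a chiral imine through its more substituted secondary enamine tautomer (aza-ene-type transition state): attack on the enamine face remote from the phenyl group of the (R)-auxiliary should set the (S) quaternary carbon, and the compact arrangement with the nitro group over nitrogen and the silyloxymethyl group exo should set the adjacent (S) methine.

Step 3
Reactants: 10 (S)-2-[(S)-1-(tert-butyldimethylsilyloxy)-3-nitropropan-2-yl]-2-methylcyclopentan-1-one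
Product: 12 (R)-3-(tert-butyldimethylsilyloxy)-2-[(S)-1-methyl-2-oxocyclopentyl]propanal, via sodium nitronate 11 (not isolated)
Conditions: NaOMe (1.05 equiv), MeOH, 0 °C; then O3, MeOH/CH2Cl2, −78 °C; N2 purge, pH 7 buffer
Reagents that add atoms: ozone [O-][O+]=O
Why: Nef reaction by ozonolysis of the nitronate C=N bond, which proceeds at −78 °C without free base, so the β-silyloxy aldehyde should neither epimerize nor eliminate; the ketone is not touched.

Step 4
Reactants: 12 (R)-3-(tert-butyldimethylsilyloxy)-2-[(S)-1-methyl-2-oxocyclopentyl]propanal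
Product: 14 (R)-5-[(S)-1-methyl-2-oxocyclopentyl]-5,6-dihydro-2H-pyran-2-one, via Z-enoate 13 (not isolated)
Conditions: (CF3CH2O)2P(O)CH2CO2Me, KN(SiMe3)2, 18-crown-6, THF, −78 °C; then 2 M aq. HCl, THF, rt to 40 °C
Reagents that add atoms: methyl bis(2,2,2-trifluoroethyl)phosphonoacetate COC(=O)CP(=O)(OCC(F)(F)F)OCC(F)(F)F
Why: Still–Gennari Z-selective Horner–Wadsworth–Emmons olefination consumes the aldehyde at −78 °C before it can epimerize, and acid then cleaves the silyl ether so that the cis hydroxy ester lactonizes; existing stereocentres are not involved.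

Step 5
Reactants: 14 (R)-5-[(S)-1-methyl-2-oxocyclopentyl]-5,6-dihydro-2H-pyran-2-one
Product: 15 (S)-5-methyl-5-[(R)-6-oxo-3,6-dihydro-2H-pyran-3-yl]cyclopent-1-en-1-yl trifluoromethanesulfonate
Conditions: Tf2O, 2,6-di-tert-butyl-4-methylpyridine, CH2Cl2, 0 °C to rt
Reagents that add atoms: trifluoromethanesulfonic anhydride O=S(=O)(OS(=O)(=O)C(F)(F)F)C(F)(F)F
Why: Enol triflate formation under non-nucleophilic base conditions is regiochemically unambiguous because the ketone has only one enolizable α-position, and the weakly basic unsaturated lactone should not react.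

Step 6
Reactants: 15 (S)-5-methyl-5-[(R)-6-oxo-3,6-dihydro-2H-pyran-3-yl]cyclopent-1-en-1-yl trifluoromethanesulfonate
Product: 17 (S)-5-{(R)-2-hydroxy-1-[(R)-5-oxooxolan-3-yl]ethyl}-5-methylcyclopent-1-en-1-yl trifluoromethanesulfonate, via hydroxymethyl δ-lactone 16 (not isolated)
Conditions: benzophenone (0.3 equiv), MeOH, hν (350 nm), rt; then camphorsulfonic acid (0.1 equiv), CH2Cl2, rt
Reagents that add atoms: methanol CO
Why: Photosensitized radical conjugate addition (Giese type) of the hydroxymethyl radical to the unsaturated δ-lactone should occur anti to the bulky C5 substituent and so set the new (R) methine, after which acid-catalysed translactonization gives the thermodynamically favoured γ-lactone and frees the primary alcohol.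

Step 7
Reactants: 17 (S)-5-{(R)-2-hydroxy-1-[(R)-5-oxooxolan-3-yl]ethyl}-5-methylcyclopent-1-en-1-yl trifluoromethanesulfonate
Product: 18 (S)-5-{(R)-2-hydroxy-1-[(3R,4S)-4-hydroxy-5-oxooxolan-3-yl]ethyl}-5-methylcyclopent-1-en-1-yl trifluoromethanesulfonate
Conditions: KN(SiMe3)2 (2.2 equiv), THF, −78 °C; 2-(phenylsulfonyl)-3-phenyloxaziridine, −78 °C; then AcOH
Reagents that add atoms: 2-(phenylsulfonyl)-3-phenyloxaziridine O=S(=O)(c1ccccc1)N1OC1c1ccccc1
Why: Enolate hydroxylation (Davis oxidation) of the alkoxide/lactone enolate dianion, with the oxaziridine approaching anti to the β-substituent of the butyrolactone, should give the trans (S) carbinol; the enol triflate is stable to the amide base at −78 °C.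

Step 8
Reactants: 18 (S)-5-{(R)-2-hydroxy-1-[(3R,4S)-4-hydroxy-5-oxooxolan-3-yl]ethyl}-5-methylcyclopent-1-en-1-yl trifluoromethanesulfonate
Product: 19 (2R)-2-[(3R,4S)-4-acetoxy-5-oxooxolan-3-yl]-2-[(1S)-1-methyl-2-(trifluoromethanesulfonyloxy)cyclopent-2-en-1-yl]ethyl acetate
Conditions: Ac2O, pyridine, DMAP (cat.), CH2Cl2, 0 °C to rt
Reagents that add atoms: acetic anhydride CC(=O)OC(C)=O
Why: DMAP-catalysed acylation of both hydroxyl groups installs the two acetates of the target; the trans α-acetoxy lactone is the thermodynamic epimer, so no stereocentre is at risk.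

Step 9
Reactants: 20 ethyl 5-oxohexanoate
Product: 21 ethyl 5-methylhex-5-enoate
Conditions: Ph3PCH3Br, KOtBu, THF, 0 °C to rt
Reagents that add atoms: methyltriphenylphosphonium bromide C[P+](c1ccccc1)(c1ccccc1)c1ccccc1.[Br-]
Why: Wittig methylenation is chemoselective for the ketone over the ester and creates the isopropenyl group; no stereocentre.

Step 10
Reactants: 21 ethyl 5-methylhex-5-enoate
Product: 22 5-methylhex-5-enal
Conditions: iBu2AlH (1.05 equiv), CH2Cl2, −78 °C
Reagents that add atoms: none
Why: Partial reduction of the ester with iBu2AlH stops at the aldehyde because the tetrahedral aluminium hemiacetal is stable at −78 °C; no stereocentre.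

Step 11
Reactants: 19 (2R)-2-[(3R,4S)-4-acetoxy-5-oxooxolan-3-yl]-2-[(1S)-1-methyl-2-(trifluoromethanesulfonyloxy)cyclopent-2-en-1-yl]ethyl acetate; 22 5-methylhex-5-enal
Product: 23 (2R)-2-[(3R,4S)-4-acetoxy-5-oxooxolan-3-yl]-2-[(1S)-2-(1-hydroxy-5-methylhex-5-en-1-yl)-1-methylcyclopent-2-en-1-yl]ethyl acetate (mixture of carbinol epimers)
Conditions: CrCl2 (4 equiv), NiCl2 (1 mol %), DMF, rt
Reagents that add atoms: none
Why: Nozaki–Hiyama–Kishi coupling (zerovalent nickel inserts into the enol triflate, transmetalation gives a trivalent chromium alkenyl that adds only to the aldehyde) tolerates acetates and the lactone; the carbinol mixture is inconsequential because it is oxidized next.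

Step 12
Reactants: 23 (2R)-2-[(3R,4S)-4-acetoxy-5-oxooxolan-3-yl]-2-[(1S)-2-(1-hydroxy-5-methylhex-5-en-1-yl)-1-methylcyclopent-2-en-1-yl]ethyl acetate
Product: 24 (2R)-2-[(3R,4S)-4-acetoxy-5-oxooxolan-3-yl]-2-[(1S)-1-methyl-2-(5-methylhex-5-enoyl)cyclopent-2-en-1-yl]ethyl acetate
Conditions: Dess–Martin periodinane, CH2Cl2, rt
Reagents that add atoms: none
Why: Dess–Martin oxidation of the allylic alcohol gives the cross-conjugation-free cyclopentenyl ketone under neutral conditions and removes the carbinol stereocentre.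

Step 13
Reactants: 24 (2R)-2-[(3R,4S)-4-acetoxy-5-oxooxolan-3-yl]-2-[(1S)-1-methyl-2-(5-methylhex-5-enoyl)cyclopent-2-en-1-yl]ethyl acetate
Product: 25 (2R)-2-[(3R,4S)-4-acetoxy-5-oxooxolan-3-yl]-2-[(1S,3aR,8aR)-1,4,4-trimethyl-8-oxodecahydroazulen-1-yl]ethyl acetate
Conditions: Fe(acac)3 (0.3 equiv), PhSiH3 (2.5 equiv), EtOH/ethylene glycol 5:1, 0.005 M, 60 °C
Reagents that add atoms: none
Why: Fe(acac)3 and PhSiH3 give a trivalent iron hydride that transfers a hydrogen atom to the electron-rich 1,1-disubstituted alkene (Markovnikov), the resulting nucleophilic tertiary radical adds to the β-carbon C3a of the cyclopentenyl ketone, and the α-keto radical is reduced by divalent iron to an iron enolate that ethanol protonates; the closest known reaction type is the metal-hydride hydrogen-atom-transfer initiated intramolecular Giese reaction (reductive olefin coupling). The seven-membered ring closes in the 7-endo-trig mode, favoured over 6-exo because the α-carbon is fully substituted and electronically mismatched with a nucleophilic radical. C3a is set by the quaternary carbon C1: the tether, anchored on the neighbouring C8a, swings over the face that carries the C1 methyl group, away from the branched side chain, so C4 ends up cis to that methyl. C8a is set on protonation of the enolate from the convex face to give the cis ring fusion, which keeps the acyl carbon trans to the side chain and is also the expected thermodynamic epimer of this enolizable centre. The step needs chemoselective hydrogen-atom transfer to the isopropenyl group in the presence of the enone, secured by the electron-poor nature of the enone, and needs ring closure to outrun reduction of the radical, secured by high dilution and the absence of any other acceptor.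

Step 14
Reactants: 25 (2R)-2-[(3R,4S)-4-acetoxy-5-oxooxolan-3-yl]-2-[(1S,3aR,8aR)-1,4,4-trimethyl-8-oxodecahydroazulen-1-yl]ethyl acetate
Product: 26 (2R)-2-[(3R,4S)-4-acetoxy-5-oxooxolan-3-yl]-2-[(1R,3aR,8aS)-1,4,4-trimethyl-8-methylidenedecahydroazulen-1-yl]ethyl acetate
Conditions: Zn, CH2Br2, TiCl4, THF/CH2Cl2, 0 °C to rt
Reagents that add atoms: dibromomethane BrCBr
Why: Takai–Lombardo methylenation uses a non-basic titanium–zinc methylidene reagent that reacts with the ketone in preference to acetates and the lactone and should not epimerize the α-stereocentre C8a (its descriptor changes from R to S only through the priority change).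

**Compound list**

1 | (tert-butyldimethylsilyloxy)acetaldehyde | CC(C)(C)[Si](C)(C)OCC=O | starting material
2 | nitromethane | C[N+](=O)[O-] | starting material
3 | 1-(tert-butyldimethylsilyloxy)-3-nitropropan-2-ol (racemic nitroaldol) | CC(C)(C)[Si](C)(C)OCC(O)C[N+](=O)[O-] | intermediate
4 | 1-(tert-butyldimethylsilyloxy)-3-nitropropan-2-yl methanesulfonate | CC(C)(C)[Si](C)(C)OCC(OS(C)(=O)=O)C[N+](=O)[O-] | intermediate
5 | (E)-tert-butyldimethyl[(3-nitroprop-2-en-1-yl)oxy]silane | CC(C)(C)[Si](C)(C)OC/C=C/[N+](=O)[O-] | intermediate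
6 | 2-methylcyclopentan-1-one (racemic) | CC1CCCC1=O | starting material
7 | (R)-1-phenylethylamine | C[C@@H](N)c1ccccc1 | starting material
8 | 2-methyl-N-[(R)-1-phenylethyl]cyclopentan-1-imine (epimers at C2, in equilibrium with its enamine tautomers) | CC1CCCC1=N[C@H](C)c1ccccc1 | intermediate
9 | (S)-2-[(S)-1-(tert-butyldimethylsilyloxy)-3-nitropropan-2-yl]-2-methyl-N-[(R)-1-phenylethyl]cyclopentan-1-imine | C1(=N[C@H](C)c2ccccc2)CCC[C@@]1(C)[C@H](CO[Si](C)(C)C(C)(C)C)C[N+](=O)[O-] | intermediate
10 | (S)-2-[(S)-1-(tert-butyldimethylsilyloxy)-3-nitropropan-2-yl]-2-methylcyclopentan-1-one | O=C1CCC[C@@]1(C)[C@H](CO[Si](C)(C)C(C)(C)C)C[N+](=O)[O-] | intermediate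
11 | sodium nitronate of 10 | O=C1CCC[C@@]1(C)[C@H](CO[Si](C)(C)C(C)(C)C)C=[N+]([O-])[O-].[Na+] | intermediate
12 | (R)-3-(tert-butyldimethylsilyloxy)-2-[(S)-1-methyl-2-oxocyclopentyl]propanal | O=C1CCC[C@@]1(C)[C@H](CO[Si](C)(C)C(C)(C)C)C=O | intermediate
13 | methyl (R,Z)-5-(tert-butyldimethylsilyloxy)-4-[(S)-1-methyl-2-oxocyclopentyl]pent-2-enoate | O=C1CCC[C@@]1(C)[C@H](CO[Si](C)(C)C(C)(C)C)/C=C\C(=O)OC | intermediate
14 | (R)-5-[(S)-1-methyl-2-oxocyclopentyl]-5,6-dihydro-2H-pyran-2-one | O=C1CCC[C@@]1(C)[C@@H]2COC(=O)C=C2 | intermediate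
15 | (S)-5-methyl-5-[(R)-6-oxo-3,6-dihydro-2H-pyran-3-yl]cyclopent-1-en-1-yl trifluoromethanesulfonate | FC(F)(F)S(=O)(=O)OC1=CCC[C@@]1(C)[C@@H]2COC(=O)C=C2 | intermediate
16 | (S)-5-[(3R,4R)-4-(hydroxymethyl)-6-oxooxan-3-yl]-5-methylcyclopent-1-en-1-yl trifluoromethanesulfonate | FC(F)(F)S(=O)(=O)OC1=CCC[C@@]1(C)[C@@H]2COC(=O)C[C@H]2CO | intermediate
17 | (S)-5-{(R)-2-hydroxy-1-[(R)-5-oxooxolan-3-yl]ethyl}-5-methylcyclopent-1-en-1-yl trifluoromethanesulfonate | FC(F)(F)S(=O)(=O)OC1=CCC[C@@]1(C)[C@H](CO)[C@@H]2COC(=O)C2 | intermediate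
18 | (S)-5-{(R)-2-hydroxy-1-[(3R,4S)-4-hydroxy-5-oxooxolan-3-yl]ethyl}-5-methylcyclopent-1-en-1-yl trifluoromethanesulfonate | FC(F)(F)S(=O)(=O)OC1=CCC[C@@]1(C)[C@H](CO)[C@@H]2COC(=O)[C@H]2O | intermediate
19 | (2R)-2-[(3R,4S)-4-acetoxy-5-oxooxolan-3-yl]-2-[(1S)-1-methyl-2-(trifluoromethanesulfonyloxy)cyclopent-2-en-1-yl]ethyl acetate | FC(F)(F)S(=O)(=O)OC1=CCC[C@@]1(C)[C@H](COC(C)=O)[C@@H]2COC(=O)[C@H]2OC(C)=O | intermediate
20 | ethyl 5-oxohexanoate | CCOC(=O)CCCC(C)=O | starting material
21 | ethyl 5-methylhex-5-enoate | CCOC(=O)CCCC(C)=C | intermediate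
22 | 5-methylhex-5-enal | O=CCCCC(C)=C | intermediate
23 | (2R)-2-[(3R,4S)-4-acetoxy-5-oxooxolan-3-yl]-2-[(1S)-2-(1-hydroxy-5-methylhex-5-en-1-yl)-1-methylcyclopent-2-en-1-yl]ethyl acetate (carbinol epimers) | C=C(C)CCCC(O)C1=CCC[C@@]1(C)[C@H](COC(C)=O)[C@@H]2COC(=O)[C@H]2OC(C)=O | intermediate
24 | (2R)-2-[(3R,4S)-4-acetoxy-5-oxooxolan-3-yl]-2-[(1S)-1-methyl-2-(5-methylhex-5-enoyl)cyclopent-2-en-1-yl]ethyl acetate | C=C(C)CCCC(=O)C1=CCC[C@@]1(C)[C@H](COC(C)=O)[C@@H]2COC(=O)[C@H]2OC(C)=O | intermediate
25 | (2R)-2-[(3R,4S)-4-acetoxy-5-oxooxolan-3-yl]-2-[(1S,3aR,8aR)-1,4,4-trimethyl-8-oxodecahydroazulen-1-yl]ethyl acetate | O=C1CCCC(C)(C)[C@@H]2CC[C@@](C)([C@H](COC(C)=O)[C@@H]3COC(=O)[C@H]3OC(C)=O)[C@H]12 | intermediate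
26 | (2R)-2-[(3R,4S)-4-acetoxy-5-oxooxolan-3-yl]-2-[(1R,3aR,8aS)-1,4,4-trimethyl-8-methylidenedecahydroazulen-1-yl]ethyl acetate | C=C1CCCC(C)(C)[C@@H]2CC[C@@](C)([C@H](COC(C)=O)[C@@H]3COC(=O)[C@H]3OC(C)=O)[C@H]12 | target

**Step count.** Total: 14 steps. Longest linear sequence: 12 steps (steps 1 to 8 and 11 to 14); steps 9 and 10 prepare the aldehyde partner.

**Steps most likely to fail**

Step 13 (key step). The tertiary radical may be reduced to an isopropyl group, or the enone may be reduced, before the 7-endo closure. Facial discrimination at C3a by the remote quaternary carbon may also be incomplete, and protonation at C8a may give some trans-fused ketone. Fallback, setting out from enone 24 and coming back at ketone 25: Markovnikov hydrobromination of the isopropenyl group (HBr in AcOH, CH2Cl2, −40 °C) should give the tertiary bromide F1. Slow syringe-pump addition of (Me3Si)3SiH and AIBN in refluxing benzene then generates the same tertiary radical by bromine-atom abstraction at a very low hydrogen-donor concentration, so that ring closure outruns reduction. If needed, brief DBU equilibration at C8a converges on the cis-fused ketone 25.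

Step 2. The tetrasubstituted enamine tautomer may react sluggishly with a β-substituted nitroalkene or compete with attack at the less substituted α-carbon. The endo/exo preference may erode and give the epimer at the side-chain methine, and the γ-silyloxy nitroalkene may isomerize under the basic conditions. Fallback, setting out from ketone 6 and coming back at aldehyde 12: 6 is converted to its thermodynamic silyl enol ether 2-methyl-1-(trimethylsilyloxy)cyclopent-1-ene F2 (Me3SiCl, NaI, Et3N, MeCN). Branch-selective iridium-catalysed asymmetric allylic alkylation ([Ir(cod)Cl]2, chiral phosphoramidite, CsF, ZnF2) with methyl (E)-4-(tert-butyldimethylsilyloxy)but-2-en-1-yl carbonate F3 (from commercial (E)-4-(tert-butyldimethylsilyloxy)but-2-en-1-ol and methyl chloroformate) should give the vinyl ketone (S)-2-[(R)-1-(tert-butyldimethylsilyloxy)but-3-en-2-yl]-2-methylcyclopentan-1-one F4. Ozonolysis of its vinyl group (O3, CH2Cl2, −78 °C; PPh3) gives aldehyde 12.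

Step 6. Triplet benzophenone may abstract hydrogen at other C–H bonds, the enol triflate may degrade on irradiation, and translactonization may be incomplete. Fallback, setting out from lactone 15 and coming back at alcohol 17: rhodium-catalysed 1,4-addition of vinylboronic acid pinacol ester ([Rh(cod)OH]2, dioxane/H2O, 40 °C), trans to the ring substituent, should give the vinyl lactone (S)-5-[(3R,4S)-4-ethenyl-6-oxooxan-3-yl]-5-methylcyclopent-1-en-1-yl trifluoromethanesulfonate F5. Selective ozonolysis of the electron-rich vinyl group (O3, −78 °C; PPh3) gives the aldehyde (S)-5-[(3R,4R)-4-formyl-6-oxooxan-3-yl]-5-methylcyclopent-1-en-1-yl trifluoromethanesulfonate F6. NaBH4 (MeOH, −20 °C) reduces it to carbinol 16, which under the same camphorsulfonic acid treatment gives 17.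

**Further compounds**

F1 | step 13 | (2R)-2-[(3R,4S)-4-acetoxy-5-oxooxolan-3-yl]-2-[(1S)-2-(5-bromo-5-methylhexanoyl)-1-methylcyclopent-2-en-1-yl]ethyl acetate | CC(C)(Br)CCCC(=O)C1=CCC[C@@]1(C)[C@H](COC(C)=O)[C@@H]2COC(=O)[C@H]2OC(C)=O
F2 | step 2 | 2-methyl-1-(trimethylsilyloxy)cyclopent-1-ene | CC1=C(O[Si](C)(C)C)CCC1
F3 | step 2 | methyl (E)-4-(tert-butyldimethylsilyloxy)but-2-en-1-yl carbonate | COC(=O)OC/C=C/CO[Si](C)(C)C(C)(C)C
F4 | step 2 | (S)-2-[(R)-1-(tert-butyldimethylsilyloxy)but-3-en-2-yl]-2-methylcyclopentan-1-one | O=C1CCC[C@@]1(C)[C@H](CO[Si](C)(C)C(C)(C)C)C=C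
F5 | step 6 | (S)-5-[(3R,4S)-4-ethenyl-6-oxooxan-3-yl]-5-methylcyclopent-1-en-1-yl trifluoromethanesulfonate | FC(F)(F)S(=O)(=O)OC1=CCC[C@@]1(C)[C@@H]2COC(=O)C[C@H]2C=C
F6 | step 6 | (S)-5-[(3R,4R)-4-formyl-6-oxooxan-3-yl]-5-methylcyclopent-1-en-1-yl trifluoromethanesulfonate | FC(F)(F)S(=O)(=O)OC1=CCC[C@@]1(C)[C@@H]2COC(=O)C[C@H]2C=O
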